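**Retrosynthetic overview**

- The strategy rests on the oxolane: C3 carries CH2OH and is bonded to C4, which carries the benzylic CH2 arm. The C3–C4 bond is therefore made by 5-exo closure of a C3 radical, released from a terminal oxirane that spans C3 and its CH2O carbon, onto a cinnamyl ether double bond. The oxolane is the last ring formed.
- The precursor is the cinnamyl ether (O1–C5 bond, Ag2O etherification) of anti epoxy alcohol 3 with cinnamyl bromide 20. Compound 3 comes from O-benzylisovanillin by vinyl addition and Sharpless kinetic resolution.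
- The dihydrobenzofuran is built first. Two SNAr steps and a TosMIC homologation on 4-bromo-2,6-difluorobenzaldehyde give an arylacetic acid; an Evans syn aldol with O-benzylvanillin sets dihydrobenzofuran C3; acid-mediated capture of the benzylic cation by the phenol closes the furan ring trans.
- Suzuki coupling and Appel bromination convert the aryl bromide into the cinnamyl bromide; hydrogenolysis of three benzyl ethers ends the route.

Key step: step 16

Remark: the kinetic resolution gives the anti (erythro) epoxy alcohol, S at the carbinol carbon and R at the oxirane carbon. Only the carbinol centre is carried into the target, because the oxirane carbon becomes the planar C3 radical. (S)-4-Benzyl-1,3-oxazolidin-2-one and (E)-3-(pinacolboryl)prop-2-en-1-ol are taken as purchasable reagents.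

**Route**

Step 1
Reactants: 1 3-(benzyloxy)-4-methoxybenzaldehyde
Product: 2 rac-1-[3-(benzyloxy)-4-methoxyphenyl]prop-2-en-1-ol
Conditions: CH2=CHMgBr, THF, 0 °C
Reagents that add atoms: vinylmagnesium bromide, C=C[Mg]Br
Why: Grignard 1,2-addition to the aryl aldehyde should give the racemic secondary allylic alcohol, and the benzyl ether is inert.

Step 2
Reactants: 2 rac-1-[3-(benzyloxy)-4-methoxyphenyl]prop-2-en-1-ol
Product: 3 (S)-[3-(benzyloxy)-4-methoxyphenyl][(2R)-oxiran-2-yl]methanol
Conditions: Ti(OiPr)4 (0.1 equiv), L-(+)-DIPT (0.15 equiv), TBHP (0.5 equiv), 4 Å MS, CH2Cl2, −20 °C; non-acidic work-up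
Reagents that add atoms: tert-butyl hydroperoxide, CC(C)(C)OO
Why: Sharpless kinetic resolution (Katsuki–Sharpless epoxidation): with L-(+)-tartrate the R alcohol should be epoxidised fast and erythro-selectively on the face the tartrate dictates, so stopping near half conversion should give the anti epoxy alcohol (S carbinol, R oxirane) and leave the S alcohol behind.

Step 3
Reactants: 4 4-bromo-2,6-difluorobenzaldehyde
Product: 5 4-bromo-2-fluoro-6-methoxybenzaldehyde
Conditions: NaOMe (1.0 equiv), MeOH, 0 °C to rt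
Reagents that add atoms: sodium methoxide, C[O-].[Na+]
Why: SNAr at a fluoride ortho to the formyl group; the first methoxy group deactivates the ring towards a second substitution, and fluoride is displaced far faster than the para bromide.

Step 4
Reactants: 5 4-bromo-2-fluoro-6-methoxybenzaldehyde
Product: 6 4-bromo-2-methoxy-6-(prop-2-en-1-yloxy)benzaldehyde
Conditions: allyl alcohol, NaH, THF, 0 °C to rt
Reagents that add atoms: allyl alcohol, C=CCO
Why: a second SNAr at the remaining aldehyde-activated fluoride installs the future furan oxygen as an allyl ether, which is orthogonal to the benzyl ethers.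

Step 5
Reactants: 6 4-bromo-2-methoxy-6-(prop-2-en-1-yloxy)benzaldehyde
Product: 8 2-[4-bromo-2-methoxy-6-(prop-2-en-1-yloxy)phenyl]acetonitrile, via N-(1-tosylalkenyl)formamide 7 (not isolated)
Conditions: TosMIC, KOtBu, DME, −40 °C; then MeOH, reflux
Reagents that add atoms: tosylmethyl isocyanide, Cc1ccc(cc1)S(=O)(=O)C[N+]#[C-]
Why: van Leusen reductive cyanation: the TosMIC anion adds to the aldehyde, the oxazoline opens to the N-formyl enamide, and methanolysis with loss of sulfinate should give the nitrile homologated by one carbon.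

Step 6
Reactants: 8 2-[4-bromo-2-methoxy-6-(prop-2-en-1-yloxy)phenyl]acetonitrile
Product: 9 2-[4-bromo-2-methoxy-6-(prop-2-en-1-yloxy)phenyl]acetic acid
Conditions: KOH, EtOH–H2O, reflux; then HCl to pH 2
Reagents that add atoms: potassium hydroxide, [K+].[OH-]; water, O
Why: basic nitrile hydrolysis; the aryl bromide and the allyl and methyl aryl ethers are stable to aqueous hydroxide.

Step 7
Reactants: 9 2-[4-bromo-2-methoxy-6-(prop-2-en-1-yloxy)phenyl]acetic acid
Product: 11 (4S)-4-benzyl-3-{2-[4-bromo-2-methoxy-6-(prop-2-en-1-yloxy)phenyl]acetyl}-1,3-oxazolidin-2-one, via mixed pivalic anhydride 10 (not isolated)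
Conditions: PivCl, Et3N, THF, −20 °C; then (S)-4-benzyl-1,3-oxazolidin-2-one, LiCl, rt
Reagents that add atoms: (S)-4-benzyl-1,3-oxazolidin-2-one, O=C1OC[C@H](Cc2ccccc2)N1; pivaloyl chloride, CC(C)(C)C(=O)Cl (its atoms stay only in 10)
Why: N-acylation of the Evans auxiliary through the mixed anhydride, which is attacked at the less hindered arylacetyl carbonyl.

Step 8
Reactants: 11 (4S)-4-benzyl-3-{2-[4-bromo-2-methoxy-6-(prop-2-en-1-yloxy)phenyl]acetyl}-1,3-oxazolidin-2-one; 12 4-(benzyloxy)-3-methoxybenzaldehyde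
Product: 14 (4S)-4-benzyl-3-[(2S,3S)-3-[4-(benzyloxy)-3-methoxyphenyl]-2-[4-bromo-2-methoxy-6-(prop-2-en-1-yloxy)phenyl]-3-hydroxypropanoyl]-1,3-oxazolidin-2-one, via Z-boron enolate 13 (not isolated)
Conditions: Bu2BOTf, iPr2NEt, CH2Cl2, 0 °C; 12, −78 to 0 °C; pH 7 buffer, MeOH, H2O2, 0 °C
Reagents that add atoms: dibutylboron triflate, CCCCB(CCCC)OS(=O)(=O)C(F)(F)F (its atoms stay only in 13)
Why: Evans syn aldol: the Z-boron enolate reacts through a Zimmerman–Traxler chair on the face away from the auxiliary benzyl group, which should set the α-carbon S (the future dihydrobenzofuran C3) and the carbinol S.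

Step 9
Reactants: 14 the syn aldol adduct
Product: 15 (1S,2R)-1-[4-(benzyloxy)-3-methoxyphenyl]-2-[4-bromo-2-methoxy-6-(prop-2-en-1-yloxy)phenyl]propane-1,3-diol
Conditions: LiBH4, MeOH (1 equiv), THF, 0 °C
Reagents that add atoms: none
Why: reductive cleavage of the imide by borohydride gives the primary alcohol without touching the α-stereocentre, the aryl bromide or the allyl ether.

Step 10
Reactants: 15 the allyl-protected diol
Product: 16 (1S,2R)-1-[4-(benzyloxy)-3-methoxyphenyl]-2-(4-bromo-2-hydroxy-6-methoxyphenyl)propane-1,3-diol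
Conditions: Pd(PPh3)4 (3 mol %), morpholine, THF, rt
Reagents that add atoms: none
Why: Tsuji–Trost deallylation: zerovalent palladium ionises the aryl allyl ether and morpholine captures the allyl fragment, while the aryl bromide does not undergo oxidative addition at room temperature.

Step 11
Reactants: 16 the phenol diol
Product: 17 [(2S,3R)-2-[4-(benzyloxy)-3-methoxyphenyl]-6-bromo-4-methoxy-2,3-dihydro-1-benzofuran-3-yl]methanol
Conditions: p-TsOH·H2O (10 mol %), CH2Cl2–MeCN (0.01 M), 0 °C to rt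
Reagents that add atoms: none
Why: acid-catalysed cyclodehydration (SN1): the para-benzyloxybenzyl cation is captured by the phenol oxygen in a five-membered closure anti to the hydroxymethyl group at C3, and any cis isomer can re-ionise and drain to trans, so C2 should be set trans to the untouched aldol-derived C3; the primary alcohol could only form an oxetane.

Step 12
Reactants: 17 the dihydrobenzofuran alcohol
Product: 18 (2S,3R)-2-[4-(benzyloxy)-3-methoxyphenyl]-3-[(benzyloxy)methyl]-6-bromo-4-methoxy-2,3-dihydro-1-benzofuran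
Conditions: NaH, BnBr, Bu4NI (cat.), THF–DMF, 0 °C to rt
Reagents that add atoms: benzyl bromide, BrCc1ccccc1
Why: Williamson etherification of the only free hydroxyl group.

Step 13
Reactants: 18 the aryl bromide
Product: 19 (2E)-3-[(2S,3R)-2-[4-(benzyloxy)-3-methoxyphenyl]-3-[(benzyloxy)methyl]-4-methoxy-2,3-dihydro-1-benzofuran-6-yl]prop-2-en-1-ol
Conditions: (E)-3-(pinacolboryl)prop-2-en-1-ol, Pd(dppf)Cl2 (5 mol %), K2CO3, dioxane–H2O, 80 °C
Reagents that add atoms: (E)-3-(4,4,5,5-tetramethyl-1,3,2-dioxaborolan-2-yl)prop-2-en-1-ol, OC/C=C/B1OC(C)(C)C(C)(C)O1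
Why: Suzuki–Miyaura coupling of the aryl bromide with the alkenylboronate proceeds with retention of the E geometry and tolerates the free allylic alcohol.

Step 14
Reactants: 19 the cinnamyl alcohol
Product: 20 (2S,3R)-2-[4-(benzyloxy)-3-methoxyphenyl]-3-[(benzyloxy)methyl]-6-[(1E)-3-bromoprop-1-en-1-yl]-4-methoxy-2,3-dihydro-1-benzofuran
Conditions: CBr4, PPh3, CH2Cl2, 0 °C; used at once
Reagents that add atoms: carbon tetrabromide, BrC(Br)(Br)Br
Why: Appel bromination of the primary allylic alcohol; the ring oxygens are meta to the side chain, so the cinnamyl bromide is not activated towards ionisation and should keep its position and geometry.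

Step 15
Reactants: 3 (S)-[3-(benzyloxy)-4-methoxyphenyl][(2R)-oxiran-2-yl]methanol (2.5 equiv, excess recovered); 20 the cinnamyl bromide
Product: 21 (2R)-2-[(S)-[3-(benzyloxy)-4-methoxyphenyl]{[(2E)-3-[(2S,3R)-2-[4-(benzyloxy)-3-methoxyphenyl]-3-[(benzyloxy)methyl]-4-methoxy-2,3-dihydro-1-benzofuran-6-yl]prop-2-en-1-yl]oxy}methyl]oxirane
Conditions: Ag2O, 4 Å MS, CH2Cl2, rt, dark
Reagents that add atoms: none
Why: silver oxide-mediated Williamson-type etherification: silver assists departure of the allylic bromide and no free alkoxide is formed, so the epoxy alcohol cannot undergo Payne rearrangement and the carbinol centre is untouched.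

Step 16
Reactants: 21 the epoxy cinnamyl ether
Product: 22 [(2R,3S,4S)-2-[3-(benzyloxy)-4-methoxyphenyl]-4-{[(2S,3R)-2-[4-(benzyloxy)-3-methoxyphenyl]-3-[(benzyloxy)methyl]-4-methoxy-2,3-dihydro-1-benzofuran-6-yl]methyl}oxolan-3-yl]methanol
Conditions: Cp2TiCl2 (3 equiv), Zn dust (6 equiv), THF, rt (green Cp2TiCl); added dropwise to 21 in THF, rt; cold 1 M HCl quench
Reagents that add atoms: none
Why: Cp2TiCl (trivalent titanium) transfers one electron to the oxirane and cleaves the C–O bond at the substituted carbon, giving a secondary β-titanoxy radical at the future C3 (Nugent–RajanBabu reductive epoxide opening, the known titanocene radical cyclisation to 3-hydroxymethyl oxolanes). The radical adds to the near carbon of the cinnamyl double bond and closes the oxolane in a 5-exo-trig mode, forming C3–C4. The benzylic radical left outside the ring is reduced by a second trivalent titanium and protonated on work-up to the CH2 arm. C3 should be set trans to the C2 aryl group because in the chair-like Beckwith–Houk transition state that aryl group is pseudo-equatorial and the CH2OTi group on the radical carbon turns away from it; C4 should be set cis to C3 by the 1,5-cis preference of a 1-substituted hex-5-enyl radical. C2 is untouched and the oxirane stereocentre is erased in the planar radical. The step needs ring closure to outrun capture of the radical by a second titanium, which would expel the β-oxygen; the styrene-type acceptor, the oxygen in the tether and slow addition of the reagent should secure this, and the benzyl ethers, aryl ethers and dihydrobenzofuran are inert.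

Step 17
Reactants: 22 the tri-O-benzyl oxolane
Product: 23 5-[(2R,3S,4S)-3-(hydroxymethyl)-4-{[(2S,3R)-2-(4-hydroxy-3-methoxyphenyl)-3-(hydroxymethyl)-4-methoxy-2,3-dihydro-1-benzofuran-6-yl]methyl}oxolan-2-yl]-2-methoxyphenol (CNP0242386.1)
Conditions: H2 (1 atm), 10% Pd/C, NaHCO3, EtOAc–EtOH, rt; stopped at full debenzylation
Reagents that add atoms: none
Why: catalytic hydrogenolysis of the three benzyl ethers; the buffered, low-pressure conditions should leave the slower-cleaving ring benzylic C–O bonds (oxolane C2–O, dihydrobenzofuran C2–O) intact.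

**Compound list**

1 | 3-(benzyloxy)-4-methoxybenzaldehyde | COc1ccc(C=O)cc1OCc1ccccc1 | starting material
2 | rac-1-[3-(benzyloxy)-4-methoxyphenyl]prop-2-en-1-ol | COc1ccc(C(O)C=C)cc1OCc1ccccc1 | intermediate
3 | (S)-[3-(benzyloxy)-4-methoxyphenyl][(2R)-oxiran-2-yl]methanol | COc1ccc([C@@H]([C@H]2CO2)O)cc1OCc1ccccc1 | intermediate
4 | 4-bromo-2,6-difluorobenzaldehyde | O=Cc1c(F)cc(Br)cc1F | starting material
5 | 4-bromo-2-fluoro-6-methoxybenzaldehyde | COc1cc(Br)cc(F)c1C=O | intermediate
6 | 4-bromo-2-methoxy-6-(prop-2-en-1-yloxy)benzaldehyde | COc1cc(Br)cc(OCC=C)c1C=O | intermediate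
7 | N-{2-[4-bromo-2-methoxy-6-(prop-2-en-1-yloxy)phenyl]-1-tosylethenyl}formamide | COc1cc(Br)cc(OCC=C)c1C=C(NC=O)S(=O)(=O)c1ccc(C)cc1 | intermediate (not isolated)
8 | 2-[4-bromo-2-methoxy-6-(prop-2-en-1-yloxy)phenyl]acetonitrile | COc1cc(Br)cc(OCC=C)c1CC#N | intermediate
9 | 2-[4-bromo-2-methoxy-6-(prop-2-en-1-yloxy)phenyl]acetic acid | COc1cc(Br)cc(OCC=C)c1CC(=O)O | intermediate
10 | 2-[4-bromo-2-methoxy-6-(prop-2-en-1-yloxy)phenyl]acetic pivalic anhydride | COc1cc(Br)cc(OCC=C)c1CC(=O)OC(=O)C(C)(C)C | intermediate (not isolated)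
11 | (4S)-4-benzyl-3-{2-[4-bromo-2-methoxy-6-(prop-2-en-1-yloxy)phenyl]acetyl}-1,3-oxazolidin-2-one | COc1cc(Br)cc(OCC=C)c1CC(=O)N1[C@@H](Cc2ccccc2)COC1=O | intermediate
12 | 4-(benzyloxy)-3-methoxybenzaldehyde | COc1cc(C=O)ccc1OCc1ccccc1 | starting material
13 | dibutylboron Z-enolate of 11 | CCCCB(CCCC)O/C(=C\c1c(OC)cc(Br)cc1OCC=C)N1[C@@H](Cc2ccccc2)COC1=O | intermediate (not isolated)
14 | (4S)-4-benzyl-3-[(2S,3S)-3-[4-(benzyloxy)-3-methoxyphenyl]-2-[4-bromo-2-methoxy-6-(prop-2-en-1-yloxy)phenyl]-3-hydroxypropanoyl]-1,3-oxazolidin-2-one | O=C1OC[C@H](Cc2ccccc2)N1C(=O)[C@@H](c1c(OC)cc(Br)cc1OCC=C)[C@H](O)c1ccc(OCc2ccccc2)c(OC)c1 | intermediate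
15 | (1S,2R)-1-[4-(benzyloxy)-3-methoxyphenyl]-2-[4-bromo-2-methoxy-6-(prop-2-en-1-yloxy)phenyl]propane-1,3-diol | OC[C@@H](c1c(OC)cc(Br)cc1OCC=C)[C@H](O)c1ccc(OCc2ccccc2)c(OC)c1 | intermediate
16 | (1S,2R)-1-[4-(benzyloxy)-3-methoxyphenyl]-2-(4-bromo-2-hydroxy-6-methoxyphenyl)propane-1,3-diol | OC[C@@H](c1c(OC)cc(Br)cc1O)[C@H](O)c1ccc(OCc2ccccc2)c(OC)c1 | intermediate
17 | [(2S,3R)-2-[4-(benzyloxy)-3-methoxyphenyl]-6-bromo-4-methoxy-2,3-dihydro-1-benzofuran-3-yl]methanol | Brc1cc(OC)c2c(c1)O[C@H](c1ccc(OCc3ccccc3)c(OC)c1)[C@H]2CO | intermediate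
18 | (2S,3R)-2-[4-(benzyloxy)-3-methoxyphenyl]-3-[(benzyloxy)methyl]-6-bromo-4-methoxy-2,3-dihydro-1-benzofuran | Brc1cc(OC)c2c(c1)O[C@H](c1ccc(OCc3ccccc3)c(OC)c1)[C@H]2COCc1ccccc1 | intermediate
19 | (2E)-3-[(2S,3R)-2-[4-(benzyloxy)-3-methoxyphenyl]-3-[(benzyloxy)methyl]-4-methoxy-2,3-dihydro-1-benzofuran-6-yl]prop-2-en-1-ol | OC/C=C/c1cc(OC)c2c(c1)O[C@H](c1ccc(OCc3ccccc3)c(OC)c1)[C@H]2COCc1ccccc1 | intermediate
20 | (2S,3R)-2-[4-(benzyloxy)-3-methoxyphenyl]-3-[(benzyloxy)methyl]-6-[(1E)-3-bromoprop-1-en-1-yl]-4-methoxy-2,3-dihydro-1-benzofuran | BrC/C=C/c1cc(OC)c2c(c1)O[C@H](c1ccc(OCc3ccccc3)c(OC)c1)[C@H]2COCc1ccccc1 | intermediate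
21 | (2R)-2-[(S)-[3-(benzyloxy)-4-methoxyphenyl]{[(2E)-3-[(2S,3R)-2-[4-(benzyloxy)-3-methoxyphenyl]-3-[(benzyloxy)methyl]-4-methoxy-2,3-dihydro-1-benzofuran-6-yl]prop-2-en-1-yl]oxy}methyl]oxirane | COc1ccc([C@@H]([C@H]2CO2)OC/C=C/c2cc(OC)c3c(c2)O[C@H](c2ccc(OCc4ccccc4)c(OC)c2)[C@H]3COCc2ccccc2)cc1OCc1ccccc1 | intermediate
22 | [(2R,3S,4S)-2-[3-(benzyloxy)-4-methoxyphenyl]-4-{[(2S,3R)-2-[4-(benzyloxy)-3-methoxyphenyl]-3-[(benzyloxy)methyl]-4-methoxy-2,3-dihydro-1-benzofuran-6-yl]methyl}oxolan-3-yl]methanol | COc1ccc([C@@H]2OC[C@@H](Cc3cc(OC)c4c(c3)O[C@H](c3ccc(OCc5ccccc5)c(OC)c3)[C@H]4COCc3ccccc3)[C@H]2CO)cc1OCc1ccccc1 | intermediate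
23 | 5-[(2R,3S,4S)-3-(hydroxymethyl)-4-{[(2S,3R)-2-(4-hydroxy-3-methoxyphenyl)-3-(hydroxymethyl)-4-methoxy-2,3-dihydro-1-benzofuran-6-yl]methyl}oxolan-2-yl]-2-methoxyphenol | COc1ccc([C@@H]2OC[C@@H](Cc3cc(OC)c4c(c3)O[C@H](c3ccc(O)c(OC)c3)[C@H]4CO)[C@H]2CO)cc1O | target

**Step count and risks**

Total: 17 steps. Longest linear sequence: 15 steps (steps 3 to 17, from 4-bromo-2,6-difluorobenzaldehyde).

Steps most likely to fail:

1. Step 15 (fragment union). The silver-promoted O-alkylation of a hindered secondary alcohol by one equivalent of a large allylic bromide may be slow, so that silver-assisted solvolysis or allylic transposition of the bromide outruns ether formation. The fallback joins the fragments by C–C instead of C–O bond formation and sets out from 3 and 18. Compound 3 is O-allylated with excess allyl bromide (Ag2O, CH2Cl2) to (2R)-2-[(S)-[3-(benzyloxy)-4-methoxyphenyl](prop-2-en-1-yloxy)methyl]oxirane F1. Compound 18 is vinylated (potassium vinyltrifluoroborate, Pd(dppf)Cl2, Cs2CO3, THF–H2O, 70 °C) to the 6-ethenyl dihydrobenzofuran F2. Olefin cross-metathesis of F2 with excess F1 (second-generation Hoveyda–Grubbs catalyst, CH2Cl2, 40 °C) should give the E cinnamyl ether, and the route is rejoined at 21.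

2. Step 16 (key radical cyclisation). The β-titanoxy radical may be captured by a second trivalent titanium centre and lose its β-oxygen before it closes, or closure may deliver too little of the 3,4-cis isomer. The fallback makes the same C3 radical without titanium and sets out from 21. Sodium benzyloxide (BnOH, NaH, DMF, 60 °C) opens the oxirane at its CH2 carbon to the secondary alcohol F3. 1,1'-Thiocarbonyldiimidazole (DMAP, CH2Cl2) converts it into the O-(imidazol-1-ylthiocarbonyl) derivative F4. Slow addition of Bu3SnH and AIBN in refluxing toluene triggers Barton–McCombie C–O scission; the radical closes 5-exo onto the cinnamyl double bond and the benzylic radical takes hydrogen from the stannane, giving the tetra-O-benzyl oxolane F5. Hydrogenolysis under the conditions of step 17 removes all four benzyl groups, and the route is rejoined at 23.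

3. Step 2 (kinetic resolution). The titanium tartrate may ionise the electron-rich benzylic allylic alcohol or its epoxy alcohol (allylic transposition, oxirane opening), which would erode both the selectivity factor and the recovery. The fallback separates the resolution from the epoxidation and sets out from 2. Immobilised Candida antarctica lipase B with vinyl acetate in MTBE at 30 °C should acylate the R alcohol (Kazlauskas rule) to (R)-1-[3-(benzyloxy)-4-methoxyphenyl]prop-2-en-1-yl acetate F6, which is separated from the S alcohol. Methanolysis (K2CO3, MeOH) gives (R)-1-[3-(benzyloxy)-4-methoxyphenyl]prop-2-en-1-ol F7. Hydroxyl-directed epoxidation (VO(acac)2 cat., TBHP, CH2Cl2, 0 °C) gives 3 together with its oxirane epimer (S)-[3-(benzyloxy)-4-methoxyphenyl][(2S)-oxiran-2-yl]methanol F8. Both carry the S carbinol centre and give the same radical in step 16, so the mixture rejoins the route at 3.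

**Further compounds**

F1 | step 15 | (2R)-2-[(S)-[3-(benzyloxy)-4-methoxyphenyl](prop-2-en-1-yloxy)methyl]oxirane | COc1ccc([C@@H]([C@H]2CO2)OCC=C)cc1OCc1ccccc1
F2 | step 15 | (2S,3R)-2-[4-(benzyloxy)-3-methoxyphenyl]-3-[(benzyloxy)methyl]-6-ethenyl-4-methoxy-2,3-dihydro-1-benzofuran | C=Cc1cc(OC)c2c(c1)O[C@H](c1ccc(OCc3ccccc3)c(OC)c1)[C@H]2COCc1ccccc1
F3 | step 16 | (1S,2R)-3-(benzyloxy)-1-[3-(benzyloxy)-4-methoxyphenyl]-1-{[(2E)-3-[(2S,3R)-2-[4-(benzyloxy)-3-methoxyphenyl]-3-[(benzyloxy)methyl]-4-methoxy-2,3-dihydro-1-benzofuran-6-yl]prop-2-en-1-yl]oxy}propan-2-ol | COc1ccc([C@@H]([C@H](O)COCc2ccccc2)OC/C=C/c2cc(OC)c3c(c2)O[C@H](c2ccc(OCc4ccccc4)c(OC)c2)[C@H]3COCc2ccccc2)cc1OCc1ccccc1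
F4 | step 16 | O-(imidazol-1-ylthiocarbonyl) derivative of F3 | COc1ccc([C@@H]([C@H](OC(=S)n2ccnc2)COCc2ccccc2)OC/C=C/c2cc(OC)c3c(c2)O[C@H](c2ccc(OCc4ccccc4)c(OC)c2)[C@H]3COCc2ccccc2)cc1OCc1ccccc1
F5 | step 16 | (2S,3R)-2-[4-(benzyloxy)-3-methoxyphenyl]-3-[(benzyloxy)methyl]-6-{[(3S,4S,5R)-5-[3-(benzyloxy)-4-methoxyphenyl]-4-[(benzyloxy)methyl]oxolan-3-yl]methyl}-4-methoxy-2,3-dihydro-1-benzofuran | COc1ccc([C@@H]2OC[C@@H](Cc3cc(OC)c4c(c3)O[C@H](c3ccc(OCc5ccccc5)c(OC)c3)[C@H]4COCc3ccccc3)[C@H]2COCc2ccccc2)cc1OCc1ccccc1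
F6 | step 2 | (R)-1-[3-(benzyloxy)-4-methoxyphenyl]prop-2-en-1-yl acetate | COc1ccc([C@H](OC(C)=O)C=C)cc1OCc1ccccc1
F7 | step 2 | (R)-1-[3-(benzyloxy)-4-methoxyphenyl]prop-2-en-1-ol | COc1ccc([C@H](O)C=C)cc1OCc1ccccc1
F8 | step 2 | (S)-[3-(benzyloxy)-4-methoxyphenyl][(2S)-oxiran-2-yl]methanol | COc1ccc([C@@H]([C@@H]2CO2)O)cc1OCc1ccccc1
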